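## The problem

The target, 3,4-dibromo-5-{[2,4-dihydroxy-6-(hydroxymethyl)-3-methoxyphenyl]methyl}benzene-1,2-diol (16), is a diarylmethane. Two pentasubstituted benzene rings are joined only through the methylene C7, so there is no ring fusion and no stereocentre, and the task is one of regiochemistry and chemoselectivity. Ring A carries five groups in a fixed order: C1 OMe flanked by the C2 and C6 hydroxyls, C3 H, C4 with the hydroxymethyl carbon C8, and C5 with the link C7. Ring B carries a vicinal dibromide (C2', C3') next to a catechol (C4', C5'). No substituent can steer another by stereochemistry; the order must come from directing effects or from the way the ring is assembled. The aryl bromides rule out hydrogenolysis, dissolving metals and halogen-metal exchange. The catechol and the pyrogallol-type ring A oxidise readily in basic air. The single methyl ether must survive whatever unmasks the four phenols, which rules out a global demethylation. The C8 hydroxymethyl group is para to the methoxy group and ionises easily in acid. The enabling feature is that ring atoms C5-C6-C1-C2-C3, with oxygen on C6, C1 and C2, form the carbon chain of a 3-methoxy-2,4-diketone whose termini are C5 (already bearing C7 and ring B) and the methyl carbon C3. The remaining ring atom C4 with its exocyclic carbon C8 is then a vicinal dicarbonyl unit, an oxalate.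

## Retrosynthesis

**Adjusting C8 and unmasking the phenols (16 to 15 to 14).** The hydroxymethyl group of 16 is taken back to the methyl ester of tetraphenol 15, and the ring B catechol of 15 to the bis(benzyl ether) 14. Reduction is placed last because a free benzylic alcohol para to the methoxy group would ionise under the Lewis acid needed to remove the benzyl groups. Benzyl ethers are chosen because they can be cleaved by BCl3 at low temperature with a cation scavenger, without hydrogen (the bromines stay) and without touching the ring A methyl ether. The forward steps ask for a cold debenzylation and an ester reduction that tolerates four acidic phenols.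

**Opening ring A (14 to 10 + 11).** The bonds C3-C4 and C4-C5 are cut, which removes C4 and C8 as dimethyl oxalate (11) and leaves the open-chain diketone 1-[4,5-bis(benzyloxy)-2,3-dibromophenyl]-4-methoxyhexane-3,5-dione (10). The neighbouring cut at C5-C7, a Friedel-Crafts benzylation of a 4-O-methylgallate, is the classical diarylmethane disconnection and is kept in reserve. The ring-forming cut is preferred because the position of every ring A substituent is then dictated by the connectivity of a chain, not by directing effects, and because the benzyl ethers never meet a strong acid while the rings are joined. The precursor 10 has one ring fewer and no aromatic regiochemistry left to solve. The forward reaction must acylate a terminal carbon of 10 with the oxalate, close the six-membered ring by aldol addition onto the new keto group, and aromatise by loss of water. C7 arrives as a methylene and C8 at the ester level.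

**Joining the chain to ring B (10 to 9 + 6).** The bond C5-C7 is cut between the diketone terminus and the benzylic carbon. This gives 3-methoxypentane-2,4-dione (9) and the benzylic bromide 1,2-bis(benzyloxy)-3,4-dibromo-5-(bromomethyl)benzene (6). The cut is chosen over a Claisen assembly of the diketone from an arylpropanoate because the terminal alkylation of a β-diketone dianion is direct and because 9 is symmetric, so only one monoalkylation product exists. The forward step needs the dianion to react at its terminal carbon and only once.

**The methoxy diketone (9 to 8 to 7).** The C1-O bond of 9 is cut to the carbenoid precursor 3-diazopentane-2,4-dione (8), which comes from acetylacetone (7) by diazo transfer. Insertion of a rhodium carbenoid into the O-H bond of methanol places the oxygen exactly on the central carbon. Direct enolate oxidation or displacement of a 3-halide would risk cleavage of the diketone.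

**The ring B bromide (6 to 5 to 4 to 3 to 2 to 1).** The bromide 6 is traced through alcohol 5 and aldehyde 4 to 2,3-dibromo-4,5-dihydroxybenzaldehyde (3). Compound 3 comes from 2,3-dibromo-4-hydroxy-5-methoxybenzaldehyde (2) by chelation-assisted demethylation, and 2 from commercial 5-bromovanillin (1) by a second bromination. The C-Br bond at C2' is cut last because the free position para to the methoxy group of 1 is the one that becomes C2'. The bromination pattern therefore follows from the vanillin oxygenation pattern. The original methyl ether is exchanged for benzyl so that no second methyl ether has to be told apart from the ring A methoxy group at the end.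

## Roads not taken

**Alternative 1:** The cut removes both carbon arms of ring A at once, C4-C8 and C5-C7. In the forward direction, CsF would release the C4-C5 aryne from the silyl triflate A2. tert-Butyl isocyanide A3 would add at C4, distal to the C6 benzyloxy group, as the polarisation of 3-alkoxyarynes requires. The C5 aryl anion would add to the ring B aldehyde 4, and the alkoxide would close onto the nitrilium carbon to give the cyclic imidate A1.
- Merits: ring A is bought as an arene, the coupling is convergent, the regiochemistry is set by the aryne, and aldehyde 4 is used two steps earlier than in the chosen plan. This type of three-component coupling is also better precedented than the key step chosen here.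
- Weak points: A2 needs a multistep synthesis with ortho silyl and triflate groups on a fully oxygenated ring. The hindered ortho-bromo aldehyde 4 is a demanding third component.
- Further weak point: A1 has the wrong oxidation level at both new carbons. The imidate must be hydrolysed and reduced to a diol, and the diaryl carbinol at C7 must then be deoxygenated without hydrogenolysis (bromines) and without ionising the equally electron-rich C8 alcohol. A stereocentre is made only to be destroyed, and four benzyl ethers must be removed.
- Comparison: the chosen plan is less convergent and its key step is less secure. Against that, C7 arrives as a methylene, only the ester needs adjusting, and the endgame after ring formation is two steps.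

**Alternative 2:** The cut removes C4-C5 and C1-C6 and builds ring A from a furan. AuCl3 (trivalent gold) would isomerise the furfuryl propargyl ether A5. The alkyne carbons become C5 and C6, the furan carbons become C4 to C1, and the furan oxygen becomes the C6 hydroxyl of the phthalan phenol A4.
- Merits: the isomerisation is catalytic and wastes no atoms, and A5 comes from aldehyde 4 by acetylide addition and etherification. The endgame is better than that of the chosen plan: ionic reduction of the doubly benzylic C7-O bond of A4 would give the C7 methylene and the free C8 alcohol together, with no ester reduction.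
- Weak points: the furan in A5 must carry a methoxy group on the carbon next to the ring oxygen and a benzyloxy group beside it. Such 2-alkoxyfurans behave as ketene acetals, are hard to make and store, and are unlikely to tolerate a Lewis-acidic gold salt.
- Further weak point: with the methoxy group on the carbon that passes through the arene oxide stage, the direction of oxide opening and the fate of that methoxy group are uncertain.
- Comparison: the chosen plan works instead with a stable, two-step diketone (9) and accepts a less elegant reduction of C8 at the end.

**Alternative 3:** The cut removes C3-C4 and C5-C6. The bis(silyloxy)diene A7 and the ring B ynone A8 would combine in a Diels-Alder reaction, and loss of methanol and of the silyl groups on mild acid work-up would give the benzophenone A6.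
- Merits: the approach is convergent and the regiochemistry follows from polarisation, since the nucleophilic methylene terminus of A7 bonds to the β-carbon of A8. C8 arrives protected at the alcohol level. A8 is two steps from aldehyde 4 and A7 two silylations from a β-keto ester. Cycloaddition-aromatisation of oxygenated dienes with ynones is established, so the ring-forming step is more secure than the one chosen here.
- Weak points: C7 arrives as a ketone. A benzophenone flanked by ortho substituents on both rings and hydrogen-bonded to the C6 hydroxyl must be reduced fully to a methylene without reductive loss of bromine and without ionising the C8-O bond para to the methoxy group.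
- Further weak point: the fully substituted ketene acetal terminus of A7 must bond to the ynone carbon that carries the bulky aroyl group.
- Comparison: the step count would be about the same. The chosen plan offers C7 at the correct oxidation level from the outset and no benzylic deoxygenation.

Key step: step 9

Remarks on the chemistry:
- 5-Bromovanillin (1) is taken as the commercial entry to ring B. It is the monobromination product of vanillin, so one further step would be needed from vanillin itself.
- Compounds 9, 10, 12 and 13 are drawn as keto tautomers although they will be largely enolised. The methoxy-bearing carbon of 10 and 12 is racemic and enolisable, which is of no consequence.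

## Route

Step 1
Reactants: 1 5-bromovanillin (3-bromo-4-hydroxy-5-methoxybenzaldehyde)
Product: 2 2,3-dibromo-4-hydroxy-5-methoxybenzaldehyde
Conditions: Br2 (1.2 equiv), Fe powder (cat.), AcOH, rt
Reagents that add atoms: bromine, BrBr
Why: Electrophilic aromatic bromination; of the two free positions the one para to the methoxy group is the more activated, and it lies next to the existing bromine, so the vicinal dibromide of ring B (C2', C3') results.

Step 2
Reactants: 2 2,3-dibromo-4-hydroxy-5-methoxybenzaldehyde
Product: 3 2,3-dibromo-4,5-dihydroxybenzaldehyde
Conditions: AlCl3 (1.2 equiv), pyridine (4.5 equiv), CH2Cl2, reflux; then aq. HCl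
Reagents that add atoms: none
Why: Chelation-assisted demethylation of an ortho-hydroxy aryl methyl ether: the aluminium phenoxide binds the neighbouring methoxy oxygen and pyridine takes the methyl group; the aldehyde and the aryl bromides are not affected.

Step 3
Reactants: 3 2,3-dibromo-4,5-dihydroxybenzaldehyde
Product: 4 4,5-bis(benzyloxy)-2,3-dibromobenzaldehyde
Conditions: BnBr (2.5 equiv), K2CO3 (3 equiv), DMF, 60 °C
Reagents that add atoms: benzyl bromide, BrCc1ccccc1
Why: Williamson ether synthesis on both phenols; benzyl ethers withstand the amide and alkoxide bases used later and can be removed by a Lewis acid without hydrogen, so the bromines are safe.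

Step 4
Reactants: 4 4,5-bis(benzyloxy)-2,3-dibromobenzaldehyde
Product: 5 [4,5-bis(benzyloxy)-2,3-dibromophenyl]methanol
Conditions: NaBH4, THF/MeOH, 0 °C
Reagents that add atoms: none
Why: Borohydride reduction of an aryl aldehyde to the benzylic alcohol; aryl bromides and benzyl ethers are inert.

Step 5
Reactants: 5 [4,5-bis(benzyloxy)-2,3-dibromophenyl]methanol
Product: 6 1,2-bis(benzyloxy)-3,4-dibromo-5-(bromomethyl)benzene
Conditions: PBr3 (0.5 equiv), CH2Cl2, 0 °C
Reagents that add atoms: phosphorus tribromide, BrP(Br)Br
Why: Conversion of a benzylic alcohol into the bromide through its phosphite ester and SN2 displacement by bromide; the short, cold reaction leaves the aryl benzyl ethers intact.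

Step 6
Reactants: 7 acetylacetone (pentane-2,4-dione)
Product: 8 3-diazopentane-2,4-dione
Conditions: 4-acetamidobenzenesulfonyl azide (p-ABSA), Et3N, MeCN, 0 °C to rt
Reagents that add atoms: 4-acetamidobenzenesulfonyl azide, CC(=O)Nc1ccc(cc1)S(=O)(=O)N=[N+]=[N-]
Why: Regitz diazo transfer to the activated methylene of a β-diketone; the doubly stabilised diazo compound is isolable.

Step 7
Reactants: 8 3-diazopentane-2,4-dione
Product: 9 3-methoxypentane-2,4-dione
Conditions: Rh2(OAc)4 (1 mol %), MeOH/CH2Cl2, 40 °C
Reagents that add atoms: methanol, CO
Why: Rhodium-carbenoid O-H insertion: loss of dinitrogen gives the carbenoid, methanol adds as an oxonium ylide and proton transfer gives the α-methoxy diketone; the large excess of methanol outruns Wolff rearrangement.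

Step 8
Reactants: 9 3-methoxypentane-2,4-dione; 6 1,2-bis(benzyloxy)-3,4-dibromo-5-(bromomethyl)benzene
Product: 10 1-[4,5-bis(benzyloxy)-2,3-dibromophenyl]-4-methoxyhexane-3,5-dione
Conditions: 9 (1.4 equiv), LiN(iPr)2 (2.8 equiv), THF, −78 to 0 °C; then 6, THF, −78 to 0 °C; aq. NH4Cl
Reagents that add atoms: none
Why: Terminal (γ) alkylation of a β-diketone 1,3-dianion: the second deprotonation occurs at a methyl group, and this less delocalised carbanion displaces the benzylic bromide (SN2) to form C5-C7; the two methyl groups of 9 are equivalent, and a slight excess of dianion guards against double alkylation.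

Step 9
Reactants: 10 1-[4,5-bis(benzyloxy)-2,3-dibromophenyl]-4-methoxyhexane-3,5-dione; 11 dimethyl oxalate
Product: 14 methyl 2-[4,5-bis(benzyloxy)-2,3-dibromobenzyl]-3,5-dihydroxy-4-methoxybenzoate, via open-chain triketo ester 12 (not isolated), via cyclic aldol adduct 13 (not isolated)
Conditions: LiN(iPr)2 (2.1 equiv), THF, −78 to −20 °C; add to (CO2Me)2 (3 equiv), THF, −78 °C; then NaOMe (6 equiv), MeOH, −78 to 45 °C; aq. HCl to pH 4, 0 °C
Reagents that add atoms: none
Why: Proposed new method: the 1,3-dianion of 10 (central carbon and, kinetically, the methyl terminus C3) should attack one ester group of 11 at −78 °C in a Claisen acylation that forms C3-C4, and collapse of the tetrahedral adduct on addition of NaOMe/MeOH gives triketo ester 12 as its stabilised enolate. Under the equilibrating methoxide conditions the C5 enolate of the C6 ketone should add to the C4 carbonyl of the α-keto ester in a 6-(enolendo)-exo-trig aldol closure of ring A to give 13, and E1cB loss of water followed by enolisation of the C2 and C6 ketones aromatises the ring to 14. The closest known reaction types are the oxalate Claisen acylation of ketone and β-diketone enolates and the base-induced aldol aromatisation of 2,4,6-triketones and triketo esters to resorcinols; their combination in one flask on a 3-alkoxy-2,4-diketone is not established. No stereocentre survives, because C1, C4 and C5 of 13 all become sp2 carbons of the arene. The step needs C-cyclisation to win over O-cyclisation to a 4-pyranone, which the basic medium secures since pyranone formation is an acid-driven dehydration, and only the closure of C5 onto C4 gives a six-membered ring (attack on the ester carbon C8 would give a seven-membered ring and every other aldol pairing a four-membered ring). The site of the first acylation does not matter, because acylation at C5 followed by aldol attack of C3 on C4 leads to the same arene, and the stabilised 2,4-dioxo ester enolate protects C4 against a second addition of dianion. The aryl bromides and benzyl ethers are inert to amide and alkoxide bases at these temperatures.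

Step 10
Reactants: 14 methyl 2-[4,5-bis(benzyloxy)-2,3-dibromobenzyl]-3,5-dihydroxy-4-methoxybenzoate
Product: 15 methyl 2-(2,3-dibromo-4,5-dihydroxybenzyl)-3,5-dihydroxy-4-methoxybenzoate
Conditions: BCl3 (6 equiv), C6HMe5 (6 equiv), CH2Cl2, −78 °C; then MeOH/CHCl3 quench
Reagents that add atoms: none
Why: Lewis-acid cleavage of aryl benzyl ethers with a non-basic cation scavenger: BCl3 ionises the benzyl ethers at low temperature and pentamethylbenzene captures the benzyl cations by Friedel-Crafts alkylation; no hydrogen is used, so the bromines stay, and at −78 °C the ring A methyl ether and the methyl ester should survive.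

Step 11
Reactants: 15 methyl 2-(2,3-dibromo-4,5-dihydroxybenzyl)-3,5-dihydroxy-4-methoxybenzoate
Product: 16 3,4-dibromo-5-{[2,4-dihydroxy-6-(hydroxymethyl)-3-methoxyphenyl]methyl}benzene-1,2-diol
Conditions: iBu2AlH (10 equiv), THF, −78 to 0 °C; aq. potassium sodium tartrate
Reagents that add atoms: none
Why: Hydride reduction of an ester to the primary alcohol; the first four equivalents are consumed by the phenols, the resulting aluminium phenoxides of ring A are meta to the ester and do not deactivate it by conjugation, iBu2AlH does not reduce aryl bromides, and the buffered work-up avoids ionising the benzylic alcohol.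

## Compound list

1 | 5-bromovanillin (3-bromo-4-hydroxy-5-methoxybenzaldehyde) | COc1cc(C=O)cc(Br)c1O | starting material
2 | 2,3-dibromo-4-hydroxy-5-methoxybenzaldehyde | COc1cc(C=O)c(Br)c(Br)c1O | intermediate
3 | 2,3-dibromo-4,5-dihydroxybenzaldehyde | O=Cc1cc(O)c(O)c(Br)c1Br | intermediate
4 | 4,5-bis(benzyloxy)-2,3-dibromobenzaldehyde | O=Cc1cc(OCc2ccccc2)c(OCc2ccccc2)c(Br)c1Br | intermediate
5 | [4,5-bis(benzyloxy)-2,3-dibromophenyl]methanol | OCc1cc(OCc2ccccc2)c(OCc2ccccc2)c(Br)c1Br | intermediate
6 | 1,2-bis(benzyloxy)-3,4-dibromo-5-(bromomethyl)benzene | BrCc1cc(OCc2ccccc2)c(OCc2ccccc2)c(Br)c1Br | intermediate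
7 | acetylacetone (pentane-2,4-dione) | CC(=O)CC(C)=O | starting material
8 | 3-diazopentane-2,4-dione | CC(=O)C(=[N+]=[N-])C(C)=O | intermediate
9 | 3-methoxypentane-2,4-dione | COC(C(C)=O)C(C)=O | intermediate
10 | 1-[4,5-bis(benzyloxy)-2,3-dibromophenyl]-4-methoxyhexane-3,5-dione (racemic, enolisable) | CC(=O)C(OC)C(=O)CCc1cc(OCc2ccccc2)c(OCc2ccccc2)c(Br)c1Br | intermediate
11 | dimethyl oxalate | COC(=O)C(=O)OC | starting material
12 | methyl 8-[4,5-bis(benzyloxy)-2,3-dibromophenyl]-5-methoxy-2,4,6-trioxooctanoate (open-chain triketo ester, racemic, not isolated) | COC(=O)C(=O)CC(=O)C(OC)C(=O)CCc1cc(OCc2ccccc2)c(OCc2ccccc2)c(Br)c1Br | intermediate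
13 | methyl 2-[4,5-bis(benzyloxy)-2,3-dibromobenzyl]-1-hydroxy-4-methoxy-3,5-dioxocyclohexane-1-carboxylate (cyclic aldol adduct, mixture of diastereomers, not isolated) | COC(=O)C1(O)CC(=O)C(OC)C(=O)C1Cc1cc(OCc2ccccc2)c(OCc2ccccc2)c(Br)c1Br | intermediate
14 | methyl 2-[4,5-bis(benzyloxy)-2,3-dibromobenzyl]-3,5-dihydroxy-4-methoxybenzoate | COC(=O)c1cc(O)c(OC)c(O)c1Cc1cc(OCc2ccccc2)c(OCc2ccccc2)c(Br)c1Br | intermediate
15 | methyl 2-(2,3-dibromo-4,5-dihydroxybenzyl)-3,5-dihydroxy-4-methoxybenzoate | COC(=O)c1cc(O)c(OC)c(O)c1Cc1cc(O)c(O)c(Br)c1Br | intermediate
16 | 3,4-dibromo-5-{[2,4-dihydroxy-6-(hydroxymethyl)-3-methoxyphenyl]methyl}benzene-1,2-diol | COc1c(O)cc(CO)c(Cc2cc(O)c(O)c(Br)c2Br)c1O | target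

## Step count and risks

Total step count: 11 steps. Longest linear sequence: 9 steps (steps 1 to 5 and 8 to 11, from 1 to 16); the diketone branch (steps 6 and 7) joins at step 8.

**Step 9 (key step, proposed new method).**
- What may go wrong: retro-Claisen fragmentation of the triketo ester by methoxide, or a second addition of dianion to the oxalate-derived carbonyl. The sequence may also stall at the open-chain stage, because the C4 carbonyl is tied up as the stabilised 2,4-dioxo ester enolate and is no longer electrophilic enough for the aldol closure. O-cyclisation to a pyranone is possible if the acidic work-up is prolonged.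
- Fallback (known chemistry): it sets out from benzylic alcohol 5 and returns at 14. A dehydrative Friedel-Crafts benzylation of commercial methyl 3,5-dihydroxy-4-methoxybenzoate F1, used in excess, with 5 under catalysis by Sc(OTf)3 in MeNO2 at 60 °C should give 14 directly. The two free positions of F1 are equivalent by symmetry, each is ortho to one hydroxyl and para to the other, and the benzylic cation from 5 is stabilised by its para benzyloxy group. Ring A is then bought, not built, and the diketone branch is not needed.

**Step 8.**
- What may go wrong: incomplete second deprotonation of the methoxy-substituted diketone; proton exchange between dianion and monoanionic product, leading to double alkylation; or competing alkylation at the central carbon or at oxygen.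
- Fallback: it sets out from 7 and 6 and returns at 10, and installs the methoxy group after the carbon-carbon bond. The dianion of acetylacetone 7 (LiN(iPr)2, 2 equiv, THF) is alkylated with 6 to give 6-[4,5-bis(benzyloxy)-2,3-dibromophenyl]hexane-2,4-dione F2. Regitz diazo transfer (p-ABSA, Et3N, MeCN) then gives 6-[4,5-bis(benzyloxy)-2,3-dibromophenyl]-3-diazohexane-2,4-dione F3. Rh2(OAc)4 in MeOH/CH2Cl2 inserts the carbenoid into the O-H bond of methanol to give 10.

**Step 10.**
- What may go wrong: loss of the ring A methyl ether, which sits between two boron phenoxides that can chelate and activate it; or C-benzylation of the electron-rich ring A at C3 by benzyl cations that escape the scavenger.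
- Fallback: it sets out from 14 and returns at 16. Acetylation of both ring A phenols (Ac2O, pyridine) gives methyl 3,5-diacetoxy-2-[4,5-bis(benzyloxy)-2,3-dibromobenzyl]-4-methoxybenzoate F4, in which the acetoxy groups cannot form boron phenoxide chelates and deactivate ring A. BCl3 with C6HMe5 at −78 °C then gives methyl 3,5-diacetoxy-2-(2,3-dibromo-4,5-dihydroxybenzyl)-4-methoxybenzoate F5. Excess iBu2AlH in THF reduces the methyl ester and removes both acetates in one operation to give 16.

**Step 11.**
- What may go wrong: precipitation of the aluminium polyphenoxide before the ester is consumed, giving incomplete reduction or arrest at the aldehyde; or acid-induced ionisation of the new benzylic alcohol during work-up, followed by etherification or oligomerisation.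
- Fallback: it sets out from 15 and returns at 16, and replaces the nucleophilic hydride by an electrophilic one. Saponification with LiOH in degassed THF/H2O under argon, then acidification, gives 2-(2,3-dibromo-4,5-dihydroxybenzyl)-3,5-dihydroxy-4-methoxybenzoic acid F6. BH3·SMe2 in THF (0 °C to rt) reduces the carboxylic acid selectively to the hydroxymethyl group of 16. No ring A hydroxyl is ortho or para to C8, so over-reduction through a quinone methide is not open.

## Further compounds

F1 | step 9 | methyl 3,5-dihydroxy-4-methoxybenzoate | COC(=O)c1cc(O)c(OC)c(O)c1
F2 | step 8 | 6-[4,5-bis(benzyloxy)-2,3-dibromophenyl]hexane-2,4-dione | CC(=O)CC(=O)CCc1cc(OCc2ccccc2)c(OCc2ccccc2)c(Br)c1Br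
F3 | step 8 | 6-[4,5-bis(benzyloxy)-2,3-dibromophenyl]-3-diazohexane-2,4-dione | CC(=O)C(=[N+]=[N-])C(=O)CCc1cc(OCc2ccccc2)c(OCc2ccccc2)c(Br)c1Br
F4 | step 10 | methyl 3,5-diacetoxy-2-[4,5-bis(benzyloxy)-2,3-dibromobenzyl]-4-methoxybenzoate | COC(=O)c1cc(OC(C)=O)c(OC)c(OC(C)=O)c1Cc1cc(OCc2ccccc2)c(OCc2ccccc2)c(Br)c1Br
F5 | step 10 | methyl 3,5-diacetoxy-2-(2,3-dibromo-4,5-dihydroxybenzyl)-4-methoxybenzoate | COC(=O)c1cc(OC(C)=O)c(OC)c(OC(C)=O)c1Cc1cc(O)c(O)c(Br)c1Br
F6 | step 11 | 2-(2,3-dibromo-4,5-dihydroxybenzyl)-3,5-dihydroxy-4-methoxybenzoic acid | COc1c(O)cc(C(O)=O)c(Cc2cc(O)c(O)c(Br)c2Br)c1O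
A1 | alternative 1 | racemic (Z)-3-[4,5-bis(benzyloxy)-2,3-dibromophenyl]-4,6-bis(benzyloxy)-N-tert-butyl-5-methoxyisobenzofuran-1(3H)-imine | CC(C)(C)/N=C1\OC(c2cc(OCc3ccccc3)c(OCc3ccccc3)c(Br)c2Br)c2c(OCc3ccccc3)c(OC)c(OCc3ccccc3)cc12
A2 | alternative 1 | 2,4-bis(benzyloxy)-3-methoxy-6-(trimethylsilyl)phenyl trifluoromethanesulfonate | COc1c(OCc2ccccc2)cc([Si](C)(C)C)c(OS(=O)(=O)C(F)(F)F)c1OCc1ccccc1
A3 | alternative 1 | tert-butyl isocyanide | CC(C)(C)[N+]#[C-]
A4 | alternative 2 | racemic 5-(benzyloxy)-1-[4,5-bis(benzyloxy)-2,3-dibromophenyl]-6-methoxy-1,3-dihydroisobenzofuran-7-ol | COc1c(OCc2ccccc2)cc2c(c1O)C(c1cc(OCc3ccccc3)c(OCc3ccccc3)c(Br)c1Br)OC2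
A5 | alternative 2 | racemic 3-(benzyloxy)-5-[({1-[4,5-bis(benzyloxy)-2,3-dibromophenyl]prop-2-yn-1-yl}oxy)methyl]-2-methoxyfuran | C#CC(OCc1cc(OCc2ccccc2)c(OC)o1)c1cc(OCc2ccccc2)c(OCc2ccccc2)c(Br)c1Br
A6 | alternative 3 | [4,5-bis(benzyloxy)-2,3-dibromophenyl][6-(tert-butyldimethylsilyloxymethyl)-2,4-dihydroxy-3-methoxyphenyl]methanone | COc1c(O)cc(CO[Si](C)(C)C(C)(C)C)c(C(=O)c2cc(OCc3ccccc3)c(OCc3ccccc3)c(Br)c2Br)c1O
A7 | alternative 3 | 1,2-dimethoxy-1,3-bis(trimethylsilyloxy)buta-1,3-diene (geometry at the ketene acetal not defined) | COC(O[Si](C)(C)C)=C(OC)C(=C)O[Si](C)(C)C
A8 | alternative 3 | 1-[4,5-bis(benzyloxy)-2,3-dibromophenyl]-4-(tert-butyldimethylsilyloxy)but-2-yn-1-one | CC(C)(C)[Si](C)(C)OCC#CC(=O)c1cc(OCc2ccccc2)c(OCc2ccccc2)c(Br)c1Br
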